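## Analysis of the target

The target is (2R,3R)-3,5,7-trihydroxy-8-methoxy-6-(3-methylbut-2-enyl)flavanone, a dihydroflavonol: a chroman-4-one (rings A and C) with an unsubstituted phenyl ring B on C2 (flavanone numbering throughout; prenyl = 3-methylbut-2-enyl). It has two adjacent stereocentres, the benzylic C2 bonded to O1 and the carbinol C3 next to the C4 ketone; both are R, so phenyl and hydroxyl are trans and both equatorial in the half-chair of ring C. C3 can epimerise by enolisation, whereas C2 is lost only if ring C opens by β-elimination of the C8a phenoxide from a C3 enolate, so base is the main threat to configuration. Ring A is a fully substituted benzene with oxygen at C5, C7, C8 and C8a, prenyl at C6 and the acyl carbon at C4a. The oxygens at C5 and C8a both flank C4a and differ only in their far neighbours (prenyl versus methoxy), so a closure onto a free phloroglucinol-type ring could equally give the 6-methoxy-8-prenyl isomer. The sensitive groups are the prenyl alkene (no hydrogenation, no peracid, acid-induced cyclisation onto the neighbouring phenols), the α-ketol (easily dehydrogenated to the flavonol) and the electron-rich ring. The strategy rests on two features: O1–C2 is the benzyl ether of the C8a phenol, and C4(=O)–C3(OH) is an α-ketol. The isomeric ketol, with C2 bonded to the ketone carbon, is a 3-hydroxy-2,3-dihydrobenzofuran-3-carbaldehyde, and its furan ring is what a carbene at the future C4 forms by insertion into the benzylic C–H bond of that ether.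

## Retrosynthetic reasoning

**23 to 22.** The last operation only uncovers the C5 and C7 phenols. Both are carried as triisopropylsilyl ethers, so one buffered fluoride treatment ends the route and neither acid nor hydrogen meets the prenyl group or the α-ketol.

**22 to 21 (key disconnection).** The C2–C3 bond of 22 is cut and C2 is joined to C4 instead, the α-ketol transform. This leads to hydroxy aldehyde 21, in which the formyl carbon is the future C3 and the carbinol carbon the future C4. Cutting here, and not at O1–C2 or C4–C4a, keeps the ether oxygen on C2 and keeps the aryl–carbonyl bond. The gain is a five-membered precursor whose only configurational demand is C2 and whose quaternary neighbour cannot enolise toward C2. The forward step must move C2 and not the aryl carbon, with retention, and must create C3 trans to phenyl.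

**21 to 20 to 18.** Two functional-group changes at C3 of the dihydrobenzofuran: the aldehyde comes from the methyl ester, the tertiary hydroxyl from oxidation of the ester enolate of 18. C3 of 18 is erased in the enolate 19, and C3 of 21 becomes the flat C4, so only C2 has to be right.

**18 to 17.** The C2–C3 bond of the dihydrobenzofuran is cut to the aryl diazoacetate 17. It forms by carbene insertion into one of the two enantiotopic benzylic C–H bonds of the benzyl ether on the C8a oxygen. This is preferred to any closure at oxygen because the ether is installed early (step 2), so the choice of O1 is settled before a ring exists. The forward step needs a chiral dirhodium tetracarboxylate to select one hydrogen, and no other C–H bond within reach of the carbene.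

**17 to 15.** The diazo group is traced to the ketone of α-keto ester 15 through its sulfonylhydrazone 16.

**15 to 14 to 13.** Protecting-group exchange. The acetal ethers of 13 are needed as directing groups for the two metalations, but an acetal CH2 on the oxygen ortho to the carbene would offer a second five-membered insertion. Both acetals are therefore exchanged for silyl ethers, which have no such C–H bond.

**13 to 10 + 11.** The aryl–carbonyl bond (C4a–C4) is cut. The last ring hydrogen of 10 lies between an acetal ether and the benzyl ether, so metalation there is unambiguous, and 11 supplies both carbons of the keto ester.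

**10 to 7 + 8.** The C6–prenyl bond is cut. The position between the two acetal ethers of 7 is the most acidified ring C–H, and copper-mediated allylation with 8 gives the linear prenyl group.

**7 to 6 to 4 to 2 to 1 (+ 3).** The C8 oxygen is traced to the formyl group of 1 by Baeyer–Villiger oxidation and methylation. In 1 the three phenol oxygens are already in place; the hydrogen bond to the formyl group leaves one ortho hydroxyl for the benzyl group of 3, and the formyl carbon marks where the fourth oxygen goes. A ring lacking the C5 oxygen would need oxygenation para to the methoxy group, where electrophiles do not go and where sterically controlled C–H borylation would not spare a benzyl ring. The peracid step is placed before the prenyl group is introduced.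

## Alternatives that were turned down

**Alternative 1:** Disconnection of C4a–C4, C4–C3 and O1–C2 back to 2-iodo-6-methoxy-3,5-bis(methoxymethoxy)-4-(3-methylbut-2-enyl)phenol A2, phenylacetylene A3 and carbon monoxide A4. In the forward step a palladium-catalysed carbonylative coupling in an amine gives an ynone whose phenol oxygen adds to the alkyne, closing ring C as flavone A1.
- For: three bonds and ring C in one convergent operation of a well-precedented type, with O1 fixed by the position of iodine. On convergence and precedent it is stronger than the chosen route.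
- Against: A1 is flat. Both stereocentres would still have to be made, by enantioselective reduction of a hindered C2=C3 bond and then oxidation at C3 through a flavanone enolate that can open ring C and racemise C2. The two weakest operations would come last. The ynone can also close 5-exo to an aurone.
- Comparison: the chosen strategy needs more steps to reach 21, but it sets C2 by a catalyst-controlled C–H insertion and never forms a flavanone enolate.

**Alternative 2:** Disconnection of C8a–O1 back to the open-chain ketone (2R,3R)-2-(tert-butyldimethylsilyloxy)-3-hydroxy-1-[2-hydroxy-5-methoxy-4-(methoxymethoxy)-3-(3-methylbut-2-enyl)phenyl]-3-phenylpropan-1-one A6. In the forward step anodic oxidation in an alcohol solvent turns the para-methoxyphenol into its quinone monoketal, the benzylic hydroxyl adds to C8a, and loss of the alcohol rearomatises to flavanone A5.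
- For: both stereocentres are made on an open chain and the closure at oxygen does not touch them. C3 is set independently instead of during a rearrangement, which is a real advantage over the chosen route. C8a is the only free position.
- Against: the oxidation must select a phenol deactivated by its ortho acyl group in the presence of the prenyl alkene, a secondary benzylic alcohol and acetal ethers. The intramolecular addition must beat solvent addition. A6, with its anti-dioxygenated chain on a pentasubstituted ring, needs a long preparation.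
- Comparison: it is as unprecedented as the chosen key step but oxidative, on the most oxidation-sensitive substrate; the chosen step is redox-neutral.

**Alternative 3:** Disconnection of C4–C4a and O1–C2 back to 2-methoxy-3,5-bis(methoxymethoxy)-4-(3-methylbut-2-enyl)phenol A8 and (2R,3S)-3-phenyloxirane-2-carbaldehyde A9. In the forward step A8, metalated with a magnesium base, adds through C4a to the aldehyde and its oxygen then opens the epoxide at the benzylic carbon, giving flavan-3,4-diol A7.
- For: the shortest and most convergent plan, with both stereocentres taken from one small enantiopure building block. On step economy it is clearly stronger.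
- Against: the ring carbon must attack at the hindered last position of a fully substituted phenol, while direct O-attack on the epoxide or 5-exo opening at the nearer epoxide carbon compete. Benzylic opening under Lewis-acid assistance has ionisation character and can erode C2. A7 must then be oxidised at C4 selectively beside the C3 hydroxyl, the prenyl group and an electron-rich ring.
- Comparison: the chosen strategy delivers C4 directly as the ketone, fixes C2 by the catalyst, and has the O1–C2 bond in place before any ring closure.

Key step: step 13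

Assumption: the (R)-tert-leucinate catalyst Rh2(R-PTTL)4 is taken to deliver the (2S) ester 18, by analogy with simple 2-(benzyloxy)aryl diazoacetates; if the sense is the opposite, Rh2(S-PTTL)4 is used with no other change.

## Route

Step 1
Reactants: 1 2,4,6-trihydroxybenzaldehyde
Product: 2 2-hydroxy-4,6-bis(methoxymethoxy)benzaldehyde
Conditions: MOMCl (2.2 equiv), i-Pr2NEt, CH2Cl2, 0 °C → rt
Reagents that add atoms: chloromethyl methyl ether, COCCl
Why: Williamson-type O-alkylation of the para and one ortho hydroxyl; the last ortho hydroxyl is held in a hydrogen bond to the formyl group and should remain free.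

Step 2
Reactants: 2 2-hydroxy-4,6-bis(methoxymethoxy)benzaldehyde; 3 benzyl bromide
Product: 4 2-(benzyloxy)-4,6-bis(methoxymethoxy)benzaldehyde
Conditions: BnBr, K2CO3, DMF, 50 °C
Reagents that add atoms: benzyl bromide (3), BrCc1ccccc1
Why: Williamson etherification of the chelated phenol under more forcing conditions; it places the benzyl group on the oxygen that becomes O1 and its CH2 becomes C2.

Step 3
Reactants: 4 2-(benzyloxy)-4,6-bis(methoxymethoxy)benzaldehyde
Product: 6 2-(benzyloxy)-4,6-bis(methoxymethoxy)phenol, via aryl formate 5 (not isolated)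
Conditions: mCPBA, CH2Cl2, 0 °C → rt; NaHCO3 wash; then K2CO3 (cat.), MeOH, rt
Reagents that add atoms: 3-chloroperoxybenzoic acid, OOC(=O)c1cccc(Cl)c1
Why: Baeyer–Villiger oxidation of an electron-rich benzaldehyde, in which the trialkoxyaryl group migrates; methanolysis of the formate frees the phenol whose oxygen becomes the C8 methoxy oxygen. No alkene is present yet.

Step 4
Reactants: 6 2-(benzyloxy)-4,6-bis(methoxymethoxy)phenol
Product: 7 1-(benzyloxy)-2-methoxy-3,5-bis(methoxymethoxy)benzene
Conditions: MeI, K2CO3, acetone, reflux
Reagents that add atoms: iodomethane, CI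
Why: O-methylation of the phenoxide (Williamson); done at once because the trialkoxyphenol is air-sensitive.

Step 5
Reactants: 7 1-(benzyloxy)-2-methoxy-3,5-bis(methoxymethoxy)benzene; 8 prenyl bromide
Product: 10 1-(benzyloxy)-2-methoxy-3,5-bis(methoxymethoxy)-4-(3-methylbut-2-enyl)benzene, via aryllithium 9 (not isolated)
Conditions: n-BuLi, THF, −20 → 0 °C; CuI (0.2 equiv), prenyl bromide, −78 °C → rt
Reagents that add atoms: 1-bromo-3-methylbut-2-ene (8), CC(C)=CCBr
Why: Directed ortho-metalation: the ring C–H between the two chelating acetal ethers should be lithiated in preference to the one between an acetal and the benzyl ether. Copper-mediated SN2 allylation then gives the linear prenyl group.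

Step 6
Reactants: 10 1-(benzyloxy)-2-methoxy-3,5-bis(methoxymethoxy)-4-(3-methylbut-2-enyl)benzene; 11 dimethyl oxalate
Product: 13 methyl 2-[2-(benzyloxy)-3-methoxy-4,6-bis(methoxymethoxy)-5-(3-methylbut-2-enyl)phenyl]-2-oxoacetate, via aryllithium 12 (not isolated)
Conditions: n-BuLi, TMEDA, THF, −20 °C; cannulated into (CO2Me)2 (3 equiv), THF, −78 °C
Reagents that add atoms: dimethyl oxalate (11), COC(=O)C(=O)OC
Why: Directed ortho-metalation at the only ring C–H left, flanked by an acetal ether and the benzyl ether. Inverse addition to excess oxalate at low temperature should stop at the hindered α-keto ester.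

Step 7
Reactants: 13 methyl 2-[2-(benzyloxy)-3-methoxy-4,6-bis(methoxymethoxy)-5-(3-methylbut-2-enyl)phenyl]-2-oxoacetate
Product: 14 methyl 2-[2-(benzyloxy)-4,6-dihydroxy-3-methoxy-5-(3-methylbut-2-enyl)phenyl]-2-oxoacetate
Conditions: HCl (1 M in MeOH), 25 → 40 °C
Reagents that add atoms: none
Why: Acid-catalysed transacetalisation removes both acetal ethers as dimethoxymethane, under the mild conditions customary for prenylated phenols. The acetals have done their work as directing groups, and one of them would otherwise sit beside the carbene.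

Step 8
Reactants: 14 methyl 2-[2-(benzyloxy)-4,6-dihydroxy-3-methoxy-5-(3-methylbut-2-enyl)phenyl]-2-oxoacetate
Product: 15 methyl 2-[2-(benzyloxy)-3-methoxy-5-(3-methylbut-2-enyl)-4,6-bis(triisopropylsilyloxy)phenyl]-2-oxoacetate
Conditions: i-Pr3SiOTf (3 equiv), 2,6-lutidine, CH2Cl2, 0 °C → reflux
Reagents that add atoms: triisopropylsilyl trifluoromethanesulfonate, CC(C)[Si](C(C)C)(C(C)C)OS(=O)(=O)C(F)(F)F
Why: Silylation of both phenols, one of them chelated, with the most reactive silyl donor. The triisopropylsilyl group has no C–H bond that can reach the carbene through a five-membered transition state, and it is the silyl group least prone to move onto the later C3 alkoxide.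

Step 9
Reactants: 15 methyl 2-[2-(benzyloxy)-3-methoxy-5-(3-methylbut-2-enyl)-4,6-bis(triisopropylsilyloxy)phenyl]-2-oxoacetate
Product: 17 methyl 2-[2-(benzyloxy)-3-methoxy-5-(3-methylbut-2-enyl)-4,6-bis(triisopropylsilyloxy)phenyl]-2-diazoacetate, via tosylhydrazone 16 (not isolated)
Conditions: TsNHNH2, toluene–MeOH, 60 °C; then DBU, CH2Cl2, 0 °C → rt
Reagents that add atoms: 4-methylbenzenesulfonohydrazide, Cc1ccc(cc1)S(=O)(=O)NN
Why: Condensation at the activated ketone of the α-keto ester, then base-induced loss of sulfinate (Bamford–Stevens reaction), gives the aryl diazoacetate.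

Step 10
Reactants: 17 methyl 2-[2-(benzyloxy)-3-methoxy-5-(3-methylbut-2-enyl)-4,6-bis(triisopropylsilyloxy)phenyl]-2-diazoacetate
Product: 18 methyl (2S,3R)-7-methoxy-5-(3-methylbut-2-enyl)-2-phenyl-4,6-bis(triisopropylsilyloxy)-2,3-dihydrobenzofuran-3-carboxylate (2,3-cis)
Conditions: Rh2(R-PTTL)4 (dirhodium tetrakis[N-phthaloyl-(R)-tert-leucinate], 2 mol %), toluene, −60 → 0 °C
Reagents that add atoms: none
Why: Loss of nitrogen on the chiral dirhodium tetracarboxylate and 1,5-insertion of the carbene carbon into the benzylic C–H bond of the ortho benzyl ether close the furan ring. The catalyst selects one of the two enantiotopic benzylic hydrogens and so sets C2 (S in 18, the arrangement of the target). The C3 configuration (cis expected) is of no consequence.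

Step 11
Reactants: 18 methyl (2S,3R)-7-methoxy-5-(3-methylbut-2-enyl)-2-phenyl-4,6-bis(triisopropylsilyloxy)-2,3-dihydrobenzofuran-3-carboxylate
Product: 20 methyl (2R,3S)-3-hydroxy-7-methoxy-5-(3-methylbut-2-enyl)-2-phenyl-4,6-bis(triisopropylsilyloxy)-2,3-dihydrobenzofuran-3-carboxylate (hydroxyl trans to phenyl), via potassium enolate 19 (not isolated)
Conditions: KN(SiMe3)2, THF, −78 °C; 2-(benzenesulfonyl)-3-phenyloxaziridine, −78 °C; AcOH, −78 °C
Reagents that add atoms: 2-(benzenesulfonyl)-3-phenyloxaziridine, O=S(=O)(c1ccccc1)N1OC1c1ccccc1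
Why: Enolate hydroxylation with an N-sulfonyloxaziridine; the oxidant should approach the flat enolate anti to the C2 phenyl group, giving the hydroxyl trans to phenyl (3S). Ring opening of the enolate would be the reverse of a 5-endo-trig closure and is slow, and after this step C3 is quaternary.

Step 12
Reactants: 20 methyl (2R,3S)-3-hydroxy-7-methoxy-5-(3-methylbut-2-enyl)-2-phenyl-4,6-bis(triisopropylsilyloxy)-2,3-dihydrobenzofuran-3-carboxylate
Product: 21 (2R,3S)-3-hydroxy-7-methoxy-5-(3-methylbut-2-enyl)-2-phenyl-4,6-bis(triisopropylsilyloxy)-2,3-dihydrobenzofuran-3-carbaldehyde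
Conditions: i-Bu2AlH (2.5 equiv), CH2Cl2, −78 °C; aq. potassium sodium tartrate
Reagents that add atoms: none
Why: Partial reduction of an α-hydroxy ester: the first equivalent forms the aluminium alkoxide of the tertiary hydroxyl, and the tetrahedral adduct of the second is held as a chelate at −78 °C until work-up releases the aldehyde.

Step 13
Reactants: 21 (2R,3S)-3-hydroxy-7-methoxy-5-(3-methylbut-2-enyl)-2-phenyl-4,6-bis(triisopropylsilyloxy)-2,3-dihydrobenzofuran-3-carbaldehyde
Product: 22 (2R,3R)-3-hydroxy-8-methoxy-6-(3-methylbut-2-enyl)-5,7-bis(triisopropylsilyloxy)flavanone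
Conditions: Al(OtBu)3 (1.2 equiv), toluene, 25 → 60 °C; aq. potassium sodium tartrate
Reagents that add atoms: none
Why: Proposed new method: the tertiary hydroxyl of 21 exchanges onto aluminium and the formyl oxygen closes a five-membered chelate, after which the C3–C2 bond shifts with its electron pair to the formyl carbon while the old carbinol carbon becomes the C4 carbonyl; the closest known reaction type is the α-ketol (acyloin) rearrangement of α-hydroxy aldehydes to α-hydroxy ketones, including ring expansions of 1-hydroxycycloalkanecarbaldehydes, which has not been used to turn a dihydrobenzofuran into a chromanone. Ring C is not closed by a cyclisation: it arises from the furan ring by a 1,2-shift through a three-centre transition state that inserts the formyl carbon between C2 and the old C3 (five to six members, new bond C2–C3 of the flavanone). C2 migrates with retention, so the configuration set in step 10 is carried over unchanged. The new centre C3 is controlled by the chelate: with the carbonyl oxygen held syn to the carbinol oxygen, C2 lies over the Re face of the formyl carbon and its suprafacial shift gives (3R), hydroxyl trans to phenyl; this is also the thermodynamic isomer (both groups equatorial), so any epimerisation of the α-ketol centre on aluminium works in the same direction. The step needs migration of C2 and not of the aryl carbon C3a: under alkoxide-driven conditions a benzylic, oxygen-bearing sp3 carbon should be the better migrating group than an electron-rich aryl carbon, its shift moves the side chain away from the neighbouring silyl ether, and only this path gives a ketone conjugated with ring A. Al(OtBu)3 is chosen over an aluminium isopropoxide because it has no transferable hydride and cannot reduce the aldehyde (Meerwein–Ponndorf–Verley reduction), and over amine bases because a free enolate of 22 could open ring C and lose C2. The driving force is the change from a hindered α-hydroxy aldehyde to an aryl ketone, together with relief of strain at the quaternary carbon.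

Step 14
Reactants: 22 (2R,3R)-3-hydroxy-8-methoxy-6-(3-methylbut-2-enyl)-5,7-bis(triisopropylsilyloxy)flavanone
Product: 23 (2R,3R)-3,5,7-trihydroxy-8-methoxy-6-(3-methylbut-2-enyl)flavanone
Conditions: Bu4NF (2.5 equiv), AcOH (3 equiv), THF, 0 °C
Reagents that add atoms: none
Why: Fluoride cleaves both aryl silyl ethers; the C5 and C7 phenoxides are stabilised by the C4 carbonyl, so cleavage should be fast. The acetic acid buffer keeps the medium from enolising C3 or opening ring C.

## Compound list

1 | 2,4,6-trihydroxybenzaldehyde | O=Cc1c(O)cc(O)cc1O | starting material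
2 | 2-hydroxy-4,6-bis(methoxymethoxy)benzaldehyde | O=Cc1c(O)cc(OCOC)cc1OCOC | intermediate
3 | benzyl bromide | BrCc1ccccc1 | starting material
4 | 2-(benzyloxy)-4,6-bis(methoxymethoxy)benzaldehyde | O=Cc1c(OCc2ccccc2)cc(OCOC)cc1OCOC | intermediate
5 | 2-(benzyloxy)-4,6-bis(methoxymethoxy)phenyl formate (not isolated) | O=COc1c(OCc2ccccc2)cc(OCOC)cc1OCOC | intermediate
6 | 2-(benzyloxy)-4,6-bis(methoxymethoxy)phenol | Oc1c(OCc2ccccc2)cc(OCOC)cc1OCOC | intermediate
7 | 1-(benzyloxy)-2-methoxy-3,5-bis(methoxymethoxy)benzene | COc1c(OCc2ccccc2)cc(OCOC)cc1OCOC | intermediate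
8 | prenyl bromide (1-bromo-3-methylbut-2-ene) | CC(C)=CCBr | starting material
9 | [4-(benzyloxy)-3-methoxy-2,6-bis(methoxymethoxy)phenyl]lithium (not isolated) | COc1c(OCc2ccccc2)cc(OCOC)c([Li])c1OCOC | intermediate
10 | 1-(benzyloxy)-2-methoxy-3,5-bis(methoxymethoxy)-4-(3-methylbut-2-enyl)benzene | COc1c(OCc2ccccc2)cc(OCOC)c(CC=C(C)C)c1OCOC | intermediate
11 | dimethyl oxalate | COC(=O)C(=O)OC | starting material
12 | [2-(benzyloxy)-3-methoxy-4,6-bis(methoxymethoxy)-5-(3-methylbut-2-enyl)phenyl]lithium (not isolated) | COc1c(OCc2ccccc2)c([Li])c(OCOC)c(CC=C(C)C)c1OCOC | intermediate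
13 | methyl 2-[2-(benzyloxy)-3-methoxy-4,6-bis(methoxymethoxy)-5-(3-methylbut-2-enyl)phenyl]-2-oxoacetate | COC(=O)C(=O)c1c(OCc2ccccc2)c(OC)c(OCOC)c(CC=C(C)C)c1OCOC | intermediate
14 | methyl 2-[2-(benzyloxy)-4,6-dihydroxy-3-methoxy-5-(3-methylbut-2-enyl)phenyl]-2-oxoacetate | COC(=O)C(=O)c1c(OCc2ccccc2)c(OC)c(O)c(CC=C(C)C)c1O | intermediate
15 | methyl 2-[2-(benzyloxy)-3-methoxy-5-(3-methylbut-2-enyl)-4,6-bis(triisopropylsilyloxy)phenyl]-2-oxoacetate | COC(=O)C(=O)c1c(OCc2ccccc2)c(OC)c(O[Si](C(C)C)(C(C)C)C(C)C)c(CC=C(C)C)c1O[Si](C(C)C)(C(C)C)C(C)C | intermediate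
16 | 4-methylbenzenesulfonylhydrazone of 15 at the ketone carbon, C=N geometry not defined (not isolated) | COC(=O)C(=NNS(=O)(=O)c1ccc(C)cc1)c1c(OCc2ccccc2)c(OC)c(O[Si](C(C)C)(C(C)C)C(C)C)c(CC=C(C)C)c1O[Si](C(C)C)(C(C)C)C(C)C | intermediate
17 | methyl 2-[2-(benzyloxy)-3-methoxy-5-(3-methylbut-2-enyl)-4,6-bis(triisopropylsilyloxy)phenyl]-2-diazoacetate | COC(=O)C(=[N+]=[N-])c1c(OCc2ccccc2)c(OC)c(O[Si](C(C)C)(C(C)C)C(C)C)c(CC=C(C)C)c1O[Si](C(C)C)(C(C)C)C(C)C | intermediate
18 | methyl (2S,3R)-7-methoxy-5-(3-methylbut-2-enyl)-2-phenyl-4,6-bis(triisopropylsilyloxy)-2,3-dihydrobenzofuran-3-carboxylate (2,3-cis) | COc1c(O[Si](C(C)C)(C(C)C)C(C)C)c(CC=C(C)C)c(O[Si](C(C)C)(C(C)C)C(C)C)c2c1O[C@H](c1ccccc1)[C@@H]2C(=O)OC | intermediate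
19 | potassium ester enolate of 18, C3 planar, C2 as in 18 (not isolated) | COC([O-])=C1c2c(O[Si](C(C)C)(C(C)C)C(C)C)c(CC=C(C)C)c(O[Si](C(C)C)(C(C)C)C(C)C)c(OC)c2O[C@@H]1c1ccccc1.[K+] | intermediate
20 | methyl (2R,3S)-3-hydroxy-7-methoxy-5-(3-methylbut-2-enyl)-2-phenyl-4,6-bis(triisopropylsilyloxy)-2,3-dihydrobenzofuran-3-carboxylate (hydroxyl trans to phenyl) | COc1c(O[Si](C(C)C)(C(C)C)C(C)C)c(CC=C(C)C)c(O[Si](C(C)C)(C(C)C)C(C)C)c2c1O[C@H](c1ccccc1)[C@]2(O)C(=O)OC | intermediate
21 | (2R,3S)-3-hydroxy-7-methoxy-5-(3-methylbut-2-enyl)-2-phenyl-4,6-bis(triisopropylsilyloxy)-2,3-dihydrobenzofuran-3-carbaldehyde (hydroxyl trans to phenyl) | COc1c(O[Si](C(C)C)(C(C)C)C(C)C)c(CC=C(C)C)c(O[Si](C(C)C)(C(C)C)C(C)C)c2c1O[C@H](c1ccccc1)[C@]2(O)C=O | intermediate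
22 | (2R,3R)-3-hydroxy-8-methoxy-6-(3-methylbut-2-enyl)-5,7-bis(triisopropylsilyloxy)flavanone (2,3-trans) | COc1c(O[Si](C(C)C)(C(C)C)C(C)C)c(CC=C(C)C)c(O[Si](C(C)C)(C(C)C)C(C)C)c2c1O[C@H](c1ccccc1)[C@@H](O)C2=O | intermediate
23 | (2R,3R)-3,5,7-trihydroxy-8-methoxy-6-(3-methylbut-2-enyl)flavanone | COc1c(O)c(CC=C(C)C)c(O)c2c1O[C@H](c1ccccc1)[C@@H](O)C2=O | target

## Step count and least certain steps

Total: 14 steps. Longest linear sequence: 14 steps from 1 (3, 8 and 11 are bought).

**Step 13 (the proposed new method).** The most likely failure is a shift of the aryl carbon C3a in place of C2. That would give a chroman-3-one in which C2 is α to the ketone; its isomerisation to 22 through the enediol would then be accompanied by enolisation toward C2 and loss of configuration. A second failure is slow rearrangement at the crowded aldehyde with transfer of the neighbouring silyl group to the carbinol oxygen.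
Fallback: the rearrangement is abandoned and ring C is closed by intramolecular acylation, with O1–C2 made first by SN2 opening of an epoxide; all steps are of known type. It sets out from 10. The benzyl ether is cleaved with LiDBB (lithium 4,4'-di-tert-butylbiphenylide) in THF at −78 °C, which spares the alkene, to give 2-methoxy-3,5-bis(methoxymethoxy)-4-(3-methylbut-2-enyl)phenol F1. N-Bromosuccinimide brominates the only free ring position to give 6-bromo-2-methoxy-3,5-bis(methoxymethoxy)-4-(3-methylbut-2-enyl)phenol F2. Its caesium salt (Cs2CO3, DMF) opens (2R,3S)-N-methoxy-N-methyl-3-phenyloxirane-2-carboxamide F3 at the benzylic carbon with inversion, giving (2R,3R)-3-[2-bromo-6-methoxy-3,5-bis(methoxymethoxy)-4-(3-methylbut-2-enyl)phenoxy]-2-hydroxy-N-methoxy-N-methyl-3-phenylpropanamide F4. The hydroxyl is protected with chloromethyl methyl ether to give (2R,3R)-3-[2-bromo-6-methoxy-3,5-bis(methoxymethoxy)-4-(3-methylbut-2-enyl)phenoxy]-N-methoxy-2-(methoxymethoxy)-N-methyl-3-phenylpropanamide F5. Bromine–lithium exchange with t-BuLi at −100 °C and attack of the aryllithium on the N-methoxy-N-methylamide (Parham cyclisation) should give (2R,3R)-8-methoxy-3,5,7-tris(methoxymethoxy)-6-(3-methylbut-2-enyl)flavanone F6. Dilute HCl in methanol removes the three acetals and the route is rejoined at 23.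

**Step 10.** The aryl ring carries two ortho substituents and cannot lie in the plane of the carbene as in the simple series, so enantioface discrimination may be poor or reversed. Insertion into a methine C–H of the neighbouring silyl group (six-membered) or reaction of the carbene with the prenyl alkene of a second molecule may also intrude.
Fallback: resolution in place of catalyst control. From 17, Rh2(OAc)4 in CH2Cl2 gives racemic methyl 2,3-cis-7-methoxy-5-(3-methylbut-2-enyl)-2-phenyl-4,6-bis(triisopropylsilyloxy)-2,3-dihydrobenzofuran-3-carboxylate F7. It is hydroxylated as in step 11 to racemic methyl 3-hydroxy-7-methoxy-5-(3-methylbut-2-enyl)-2-phenyl-4,6-bis(triisopropylsilyloxy)-2,3-dihydrobenzofuran-3-carboxylate F8. Preparative chromatography on a chiral stationary phase separates the enantiomers, and the (2R,3S) enantiomer is 20.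

**Step 9.** Condensation at a ketone flanked by a benzyl ether and a silyl ether may be slow or incomplete, with loss of a silyl group on prolonged heating.
Fallback: dehydrogenation of a free hydrazone instead of sulfinate elimination. From 15, hydrazine hydrate (ethanol, catalytic AcOH) gives methyl 2-[2-(benzyloxy)-3-methoxy-5-(3-methylbut-2-enyl)-4,6-bis(triisopropylsilyloxy)phenyl]-2-hydrazinylideneacetate F9, which MnO2 in CH2Cl2 oxidises to 17.

**Step 11.** The potassium alkoxide formed at C3 sits next to the C4 silyl ether and may take over the silyl group, or the enolate may open the furan ring by β-elimination of the phenoxide.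
Fallback: oxidation of a neutral silyl enol ether of the aldehyde, which replaces steps 11 and 12. From 18, i-Bu2AlH at −78 °C gives (2S,3R)-7-methoxy-5-(3-methylbut-2-enyl)-2-phenyl-4,6-bis(triisopropylsilyloxy)-2,3-dihydrobenzofuran-3-carbaldehyde F10. Soft enolisation (Me3SiOTf, Et3N) gives (2R)-7-methoxy-5-(3-methylbut-2-enyl)-2-phenyl-4,6-bis(triisopropylsilyloxy)-3-[(trimethylsilyloxy)methylidene]-2,3-dihydrobenzofuran F11. Oxidation with the same N-sulfonyloxaziridine, anti to phenyl, and desilylation on work-up give 21.

**Step 12.** Over-reduction to the diol, or no reaction at the hindered ester, is possible.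
Fallback: full reduction and selective re-oxidation. From 20, LiAlH4 (THF, 0 °C) gives (2R,3R)-3-(hydroxymethyl)-7-methoxy-5-(3-methylbut-2-enyl)-2-phenyl-4,6-bis(triisopropylsilyloxy)-2,3-dihydrobenzofuran-3-ol F12. Its primary alcohol alone is oxidised with SO3·pyridine, DMSO and i-Pr2NEt (Parikh–Doering oxidation) to 21.

## Further compounds

F1 | step 13 | 2-methoxy-3,5-bis(methoxymethoxy)-4-(3-methylbut-2-enyl)phenol | COc1c(O)cc(OCOC)c(CC=C(C)C)c1OCOC
F2 | step 13 | 6-bromo-2-methoxy-3,5-bis(methoxymethoxy)-4-(3-methylbut-2-enyl)phenol | COc1c(O)c(Br)c(OCOC)c(CC=C(C)C)c1OCOC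
F3 | step 13 | (2R,3S)-N-methoxy-N-methyl-3-phenyloxirane-2-carboxamide | CON(C)C(=O)[C@@H]1O[C@H]1c1ccccc1
F4 | step 13 | (2R,3R)-3-[2-bromo-6-methoxy-3,5-bis(methoxymethoxy)-4-(3-methylbut-2-enyl)phenoxy]-2-hydroxy-N-methoxy-N-methyl-3-phenylpropanamide | COc1c(O[C@H](c2ccccc2)[C@@H](O)C(=O)N(C)OC)c(Br)c(OCOC)c(CC=C(C)C)c1OCOC
F5 | step 13 | (2R,3R)-3-[2-bromo-6-methoxy-3,5-bis(methoxymethoxy)-4-(3-methylbut-2-enyl)phenoxy]-N-methoxy-2-(methoxymethoxy)-N-methyl-3-phenylpropanamide | COc1c(O[C@H](c2ccccc2)[C@@H](OCOC)C(=O)N(C)OC)c(Br)c(OCOC)c(CC=C(C)C)c1OCOC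
F6 | step 13 | (2R,3R)-8-methoxy-3,5,7-tris(methoxymethoxy)-6-(3-methylbut-2-enyl)flavanone | COc1c(OCOC)c(CC=C(C)C)c(OCOC)c2c1O[C@H](c1ccccc1)[C@@H](OCOC)C2=O
F7 | step 10 | racemic methyl 2,3-cis-7-methoxy-5-(3-methylbut-2-enyl)-2-phenyl-4,6-bis(triisopropylsilyloxy)-2,3-dihydrobenzofuran-3-carboxylate | COc1c(O[Si](C(C)C)(C(C)C)C(C)C)c(CC=C(C)C)c(O[Si](C(C)C)(C(C)C)C(C)C)c2c1OC(c1ccccc1)C2C(=O)OC
F8 | step 10 | racemic methyl 3-hydroxy-7-methoxy-5-(3-methylbut-2-enyl)-2-phenyl-4,6-bis(triisopropylsilyloxy)-2,3-dihydrobenzofuran-3-carboxylate (hydroxyl trans to phenyl) | COc1c(O[Si](C(C)C)(C(C)C)C(C)C)c(CC=C(C)C)c(O[Si](C(C)C)(C(C)C)C(C)C)c2c1OC(c1ccccc1)C2(O)C(=O)OC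
F9 | step 9 | methyl 2-[2-(benzyloxy)-3-methoxy-5-(3-methylbut-2-enyl)-4,6-bis(triisopropylsilyloxy)phenyl]-2-hydrazinylideneacetate | COC(=O)C(=NN)c1c(OCc2ccccc2)c(OC)c(O[Si](C(C)C)(C(C)C)C(C)C)c(CC=C(C)C)c1O[Si](C(C)C)(C(C)C)C(C)C
F10 | step 11 | (2S,3R)-7-methoxy-5-(3-methylbut-2-enyl)-2-phenyl-4,6-bis(triisopropylsilyloxy)-2,3-dihydrobenzofuran-3-carbaldehyde | COc1c(O[Si](C(C)C)(C(C)C)C(C)C)c(CC=C(C)C)c(O[Si](C(C)C)(C(C)C)C(C)C)c2c1O[C@H](c1ccccc1)[C@@H]2C=O
F11 | step 11 | (2R)-7-methoxy-5-(3-methylbut-2-enyl)-2-phenyl-4,6-bis(triisopropylsilyloxy)-3-[(trimethylsilyloxy)methylidene]-2,3-dihydrobenzofuran | COc1c(O[Si](C(C)C)(C(C)C)C(C)C)c(CC=C(C)C)c(O[Si](C(C)C)(C(C)C)C(C)C)c2c1O[C@H](c1ccccc1)C2=CO[Si](C)(C)C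
F12 | step 12 | (2R,3R)-3-(hydroxymethyl)-7-methoxy-5-(3-methylbut-2-enyl)-2-phenyl-4,6-bis(triisopropylsilyloxy)-2,3-dihydrobenzofuran-3-ol | COc1c(O[Si](C(C)C)(C(C)C)C(C)C)c(CC=C(C)C)c(O[Si](C(C)C)(C(C)C)C(C)C)c2c1O[C@H](c1ccccc1)[C@]2(O)CO
A1 | alternative 1 | 8-methoxy-5,7-bis(methoxymethoxy)-6-(3-methylbut-2-enyl)flavone | COc1c(OCOC)c(CC=C(C)C)c(OCOC)c2c1OC(c1ccccc1)=CC2=O
A2 | alternative 1 | 2-iodo-6-methoxy-3,5-bis(methoxymethoxy)-4-(3-methylbut-2-enyl)phenol | COc1c(O)c(I)c(OCOC)c(CC=C(C)C)c1OCOC
A3 | alternative 1 | phenylacetylene | C#Cc1ccccc1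
A4 | alternative 1 | carbon monoxide | [C-]#[O+]
A5 | alternative 2 | (2R,3R)-3-(tert-butyldimethylsilyloxy)-5-hydroxy-8-methoxy-7-(methoxymethoxy)-6-(3-methylbut-2-enyl)flavanone | COc1c(OCOC)c(CC=C(C)C)c(O)c2c1O[C@H](c1ccccc1)[C@@H](O[Si](C)(C)C(C)(C)C)C2=O
A6 | alternative 2 | (2R,3R)-2-(tert-butyldimethylsilyloxy)-3-hydroxy-1-[2-hydroxy-5-methoxy-4-(methoxymethoxy)-3-(3-methylbut-2-enyl)phenyl]-3-phenylpropan-1-one | O[C@H](c1ccccc1)[C@@H](O[Si](C)(C)C(C)(C)C)C(=O)c1cc(OC)c(OCOC)c(CC=C(C)C)c1O
A7 | alternative 3 | 2,3-trans-8-methoxy-5,7-bis(methoxymethoxy)-6-(3-methylbut-2-enyl)flavan-3,4-diol, C2 and C3 as in the target, one C4 epimer | COc1c(OCOC)c(CC=C(C)C)c(OCOC)c2c1O[C@H](c1ccccc1)[C@@H](O)[C@@H]2O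
A8 | alternative 3 | 2-methoxy-3,5-bis(methoxymethoxy)-4-(3-methylbut-2-enyl)phenol | COc1c(O)cc(OCOC)c(CC=C(C)C)c1OCOC
A9 | alternative 3 | (2R,3S)-3-phenyloxirane-2-carbaldehyde | O=C[C@@H]1O[C@H]1c1ccccc1
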